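**Plan**

- Retrosynthesis: O8 is masked as a benzyl ether and the O7 methyl group is removed. Ring A is then opened at C5–C6 (retro-Claisen), followed by cuts at C7–C8 (acetyl unit), C4a–C5 (ester carbon) and C2–C1' (ring B).
- Enabling feature: the oxygens on C5 and C7 of ring A are 1,3-related, as expected for an ester carbon and a ketone carbon bridged by a former methyl group (C6), and C8 bears one more oxygen. Kojic acid already supplies ring C (O1, C2, C3–O, C4=O, C4a, C8a) and the oxygenated C8 as its CH2OH group.
- Forward order: ring C is present from the start. C2 and then C4a are brominated, ring B is coupled to C2, the ester carbon is placed on C4a and the acetyl group on C8. Ring A closes last, by attack of C6 on C5.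
- Selectivity design: both brominations precede the arrival of the electron-rich ring B. The benzyl group distinguishes O8 from O7, and the C4=O···HO5 hydrogen bond distinguishes O5 from O7.
- Stereochemistry: the target is achiral. The only stereocentre of the route (C8 in 10) is racemic and disappears on aromatisation.

Key step: step 8

Remark: atoms are addressed by flavone numbering (O1, C2 … C8a; rings A, B, C) even in the monocyclic precursors, while compound names follow their own systematic numbering.

**Step 1**
Reactants: 1 kojic acid (5-hydroxy-2-(hydroxymethyl)-4H-pyran-4-one)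
Product: 2 2-bromo-3-hydroxy-6-(hydroxymethyl)-4H-pyran-4-one
Conditions: NBS (1.05 equiv), DMF, 0 °C → rt, dark
Reagents that add atoms: N-bromosuccinimide, O=C1CCC(=O)N1Br
Why: Electrophilic bromination of an enol, in which the free enolic OH makes the adjacent ring CH (future C2) by far the most nucleophilic carbon, the site at which kojic acid is known to be substituted.

**Step 2**
Reactants: 2 2-bromo-3-hydroxy-6-(hydroxymethyl)-4H-pyran-4-one
Product: 3 2-bromo-6-(hydroxymethyl)-3-methoxy-4H-pyran-4-one
Conditions: MeI (1.2 equiv), K2CO3 (1.2 equiv), DMF, rt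
Reagents that add atoms: iodomethane, CI
Why: Williamson O-alkylation in which K2CO3 deprotonates only the acidic enolic OH, so the primary alcohol stays free and the future 3-OMe group is installed.

**Step 3**
Reactants: 3 2-bromo-6-(hydroxymethyl)-3-methoxy-4H-pyran-4-one
Product: 4 6-[(benzyloxy)methyl]-2-bromo-3-methoxy-4H-pyran-4-one
Conditions: BnOC(=NH)CCl3 (1.5 equiv), TfOH (10 mol %), CH2Cl2/cyclohexane, 0 °C → rt
Reagents that add atoms: benzyl 2,2,2-trichloroacetimidate, N=C(OCc1ccccc1)C(Cl)(Cl)Cl
Why: Acid-catalysed trichloroacetimidate benzylation needs no alkoxide, which would otherwise displace the vinylogous acyl bromide by addition–elimination.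

**Step 4**
Reactants: 4 6-[(benzyloxy)methyl]-2-bromo-3-methoxy-4H-pyran-4-one
Product: 5 2-[(benzyloxy)methyl]-3,6-dibromo-5-methoxy-4H-pyran-4-one
Conditions: NBS (1.1 equiv), MeCN, 50 °C, dark
Reagents that add atoms: N-bromosuccinimide, O=C1CCC(=O)N1Br
Why: Electrophilic α-halogenation of a 4-pyranone (a vinylogous ester) at the only ring CH left (future C4a), which is α to C4=O and β to O1, carried out while no electron-rich arene is present to compete.

**Step 5**
Reactants: 5 2-[(benzyloxy)methyl]-3,6-dibromo-5-methoxy-4H-pyran-4-one; 6 (2,3,4-trimethoxyphenyl)boronic acid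
Product: 7 2-[(benzyloxy)methyl]-3-bromo-5-methoxy-6-(2,3,4-trimethoxyphenyl)-4H-pyran-4-one
Conditions: 6 (1.05 equiv), Pd(PPh3)4 (5 mol %), K3PO4, 1,4-dioxane/H2O, 60 °C
Reagents that add atoms: none
Why: Site-selective Suzuki–Miyaura coupling, in which zerovalent palladium inserts faster into the C–Br bond on the carbon bound to O1 and β to the carbonyl (a vinylogous acyl bromide) than into the more hindered, more electron-rich α-C–Br bond, the usual order for α,β-dihalogenated enones and 2,3-dihalogenated oxygen heterocycles.

**Step 6**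
Reactants: 7 2-[(benzyloxy)methyl]-3-bromo-5-methoxy-6-(2,3,4-trimethoxyphenyl)-4H-pyran-4-one
Product: 8 methyl 2-[(benzyloxy)methyl]-5-methoxy-4-oxo-6-(2,3,4-trimethoxyphenyl)-4H-pyran-3-carboxylate
Conditions: Pd(OAc)2 (5 mol %), dppf (10 mol %), CO (5 bar), Et3N, MeOH/DMF, 80 °C
Reagents that add atoms: carbon monoxide, [C-]#[O+]; methanol, CO
Why: Palladium-catalysed alkoxycarbonylation (oxidative addition, CO insertion, methanolysis of the acylpalladium species) places the future C5 on C4a, as known for α-bromo enones, 3-halochromones and brominated 4-pyridinones.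

**Step 7**
Reactants: 8 methyl 2-[(benzyloxy)methyl]-5-methoxy-4-oxo-6-(2,3,4-trimethoxyphenyl)-4H-pyran-3-carboxylate; 9 1-acetyl-1H-benzotriazole
Product: 10 methyl 2-[1-(benzyloxy)-2-oxopropyl]-5-methoxy-4-oxo-6-(2,3,4-trimethoxyphenyl)-4H-pyran-3-carboxylate (racemic)
Conditions: LiN(SiMe3)2 (2.1 equiv), THF, −78 °C; 9 (1.3 equiv), −78 → 0 °C; AcOH quench
Reagents that add atoms: none
Why: C-acylation of the extended enolate of a 2-alkyl-4-pyranone, whose OCH2 protons are vinylogously activated by C4=O and the ester; this stabilised anion calls for an irreversible acyl donor (N-acylbenzotriazoles C-acylate β-dicarbonyl-type enolates, whereas an N-methoxy-N-methylamide would be too sluggish), the second equivalent of base stores the more acidic product as its enolate, and the new C8 stereocentre is formed racemic and is lost in step 8.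

**Step 8**
Reactants: 10 methyl 2-[1-(benzyloxy)-2-oxopropyl]-5-methoxy-4-oxo-6-(2,3,4-trimethoxyphenyl)-4H-pyran-3-carboxylate
Product: 12 8-(benzyloxy)-5,7-dihydroxy-3-methoxy-2-(2,3,4-trimethoxyphenyl)-4H-chromen-4-one, via triketone tautomer 11 (not isolated)
Conditions: LiN(iPr)2 (3.3 equiv), THF, −78 → 0 °C; then 1 M HCl
Reagents that add atoms: none
Why: LiN(iPr)2 first removes the doubly activated C8–H and then a proton of the acetyl CH3 group, giving a 1,3-dianion of the acetoacetate type whose terminal carbon (C6) adds to the ester carbonyl on C4a (C5); methoxide leaves to give 11, and a third equivalent of base enolises it to the resorcinol-type bis(phenoxide), which makes the closure irreversible. The closest known reactions are the Dieckmann-type (intramolecular Claisen) cyclisation of 2-(2-oxopropyl)benzoates to naphthalene-1,3-diols and the Claisen-mode aromatisation of poly-β-carbonyl esters. Ring A closes in a 6-(enolexo)-exo-trig mode with formation of the C5–C6 bond. No stereocentre is created, and the racemic C8 of 10 becomes sp2. The step needs C6 rather than C8 or the enolate oxygen as nucleophile and the ester rather than C4=O as electrophile: C8 could only form a four-membered ring, C4 lies trans to C8 across the C4a=C8a bond and is out of reach, and O-acylation is reversible because the liberated LiOMe reopens the enol lactone, whereas only the C-acylated product aromatises. The negative charge spread over ring C in the mono- and dianion also protects C2 and C4 against addition of the base.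

**Step 9**
Reactants: 12 8-(benzyloxy)-5,7-dihydroxy-3-methoxy-2-(2,3,4-trimethoxyphenyl)-4H-chromen-4-one
Product: 13 8-(benzyloxy)-5-hydroxy-3,7-dimethoxy-2-(2,3,4-trimethoxyphenyl)-4H-chromen-4-one
Conditions: Me2SO4 (1.05 equiv), K2CO3 (1.5 equiv), acetone, reflux
Reagents that add atoms: dimethyl sulfate, COS(=O)(=O)OC
Why: Chemoselective Williamson methylation, in which the 5-OH is held in a hydrogen bond to C4=O and is much less acidic and nucleophilic than the 7-OH, while O8 is blocked as its benzyl ether, so one equivalent of reagent should alkylate O7 only.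

**Step 10**
Reactants: 13 8-(benzyloxy)-5-hydroxy-3,7-dimethoxy-2-(2,3,4-trimethoxyphenyl)-4H-chromen-4-one
Product: 14 5,8-dihydroxy-3,7-dimethoxy-2-(2,3,4-trimethoxyphenyl)-4H-chromen-4-one (5,8-dihydroxy-3,7,2',3',4'-pentamethoxyflavone)
Conditions: H2 (1 atm), 10% Pd/C, degassed EtOAc/MeOH, rt; work-up under argon
Reagents that add atoms: none
Why: Hydrogenolysis of an aryl benzyl ether, under which the tetrasubstituted C2=C3 bond, the carbonyl group and the methyl ethers are inert, with air excluded because the product is a para-hydroquinone.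

**Compound list**

1 | kojic acid (5-hydroxy-2-(hydroxymethyl)-4H-pyran-4-one) | O=c1cc(CO)occ1O | starting material
2 | 2-bromo-3-hydroxy-6-(hydroxymethyl)-4H-pyran-4-one | O=c1cc(CO)oc(Br)c1O | intermediate
3 | 2-bromo-6-(hydroxymethyl)-3-methoxy-4H-pyran-4-one | O=c1cc(CO)oc(Br)c1OC | intermediate
4 | 6-[(benzyloxy)methyl]-2-bromo-3-methoxy-4H-pyran-4-one | O=c1cc(COCc2ccccc2)oc(Br)c1OC | intermediate
5 | 2-[(benzyloxy)methyl]-3,6-dibromo-5-methoxy-4H-pyran-4-one | O=c1c(Br)c(COCc2ccccc2)oc(Br)c1OC | intermediate
6 | (2,3,4-trimethoxyphenyl)boronic acid | COc1ccc(B(O)O)c(OC)c1OC | starting material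
7 | 2-[(benzyloxy)methyl]-3-bromo-5-methoxy-6-(2,3,4-trimethoxyphenyl)-4H-pyran-4-one | O=c1c(Br)c(COCc2ccccc2)oc(-c2ccc(OC)c(OC)c2OC)c1OC | intermediate
8 | methyl 2-[(benzyloxy)methyl]-5-methoxy-4-oxo-6-(2,3,4-trimethoxyphenyl)-4H-pyran-3-carboxylate | COC(=O)c1c(COCc2ccccc2)oc(-c2ccc(OC)c(OC)c2OC)c(OC)c1=O | intermediate
9 | 1-acetyl-1H-benzotriazole | CC(=O)n1nnc2ccccc21 | starting material
10 | methyl 2-[1-(benzyloxy)-2-oxopropyl]-5-methoxy-4-oxo-6-(2,3,4-trimethoxyphenyl)-4H-pyran-3-carboxylate (racemic, configurationally labile) | COC(=O)c1c(C(OCc2ccccc2)C(C)=O)oc(-c2ccc(OC)c(OC)c2OC)c(OC)c1=O | intermediate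
11 | 8-(benzyloxy)-3-methoxy-2-(2,3,4-trimethoxyphenyl)-6H-chromene-4,5,7(8H)-trione (present as its lithium enolate, not isolated) | COc1ccc(-c2oc3c(c(=O)c2OC)C(=O)CC(=O)C3OCc2ccccc2)c(OC)c1OC | intermediate
12 | 8-(benzyloxy)-5,7-dihydroxy-3-methoxy-2-(2,3,4-trimethoxyphenyl)-4H-chromen-4-one | COc1ccc(-c2oc3c(OCc4ccccc4)c(O)cc(O)c3c(=O)c2OC)c(OC)c1OC | intermediate
13 | 8-(benzyloxy)-5-hydroxy-3,7-dimethoxy-2-(2,3,4-trimethoxyphenyl)-4H-chromen-4-one | COc1ccc(-c2oc3c(OCc4ccccc4)c(OC)cc(O)c3c(=O)c2OC)c(OC)c1OC | intermediate
14 | 5,8-dihydroxy-3,7-dimethoxy-2-(2,3,4-trimethoxyphenyl)-4H-chromen-4-one | COc1ccc(-c2oc3c(O)c(OC)cc(O)c3c(=O)c2OC)c(OC)c1OC | target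

Total step count: 10. Longest linear sequence: 10 steps, from kojic acid 1.

**Steps most likely to fail**

**Step 8 (closure of ring A).**
- What may go wrong: the second deprotonation may stay incomplete. The monoanion would then live long enough for acylation of its enolate oxygen by the ester, for migration of the benzyl group from oxygen to the carbanionic C8, or for opening of ring C by the base.
- Fallback, from 10 back to 12: the acidic C8–H is taken out of play before the same C5–C6 bond is made.
- Silylation of 10 (tBuMe2SiOTf, Et3N, CH2Cl2, 0 °C) should give, as an E/Z mixture, methyl 2-[1-(benzyloxy)-2-(tert-butyldimethylsilyloxy)prop-1-enyl]-5-methoxy-4-oxo-6-(2,3,4-trimethoxyphenyl)-4H-pyran-3-carboxylate F1.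
- A single deprotonation of its allylic CH3 group with LiN(iPr)2 in THF (γ-deprotonation of a β-oxygenated unsaturated carbonyl system) gives a trienolate in which C7–C8 is a single bond, so the alkene geometry no longer matters.
- C6 then attacks the ester carbon. Loss of methoxide and tautomerisation should give 8-(benzyloxy)-7-(tert-butyldimethylsilyloxy)-5-hydroxy-3-methoxy-2-(2,3,4-trimethoxyphenyl)-4H-chromen-4-one F2.
- Bu4NF in THF then frees the 7-OH and returns 12.

**Step 7 (acetylation at C8).**
- What may go wrong: the strongly delocalised anion may be acylated on oxygen instead of carbon, or may react too slowly at the hindered, alkoxy-substituted carbon, so that the acyl donor is consumed by the excess base.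
- Fallback, from 7 back to 10: the two C–C bond formations are exchanged, so the carbanion is made while C4a still bears bromine and is less stabilised and more nucleophilic.
- Treating 7 with LiN(SiMe3)2 in THF at −78 °C and then N-methoxy-N-methylacetamide should give 2-[1-(benzyloxy)-2-oxopropyl]-3-bromo-5-methoxy-6-(2,3,4-trimethoxyphenyl)-4H-pyran-4-one F3 through a chelated tetrahedral intermediate.
- Methoxycarbonylation of F3 under the catalyst system of step 6, with MeOH as the main solvent to favour methanolysis of the acylpalladium species over capture by the side-chain enol, then gives 10.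

**Step 5 (site-selective coupling).**
- What may go wrong: discrimination between the two C–Br bonds may erode, leading to coupling at both positions. The aqueous base may also hydrolyse the vinylogous acyl bromide before transmetalation, aggravated by protodeboronation of the ortho-substituted boronic acid.
- Fallback, from 1 back to 7: selectivity is moved from the position of the halogen to its identity.
- Iodination of 1 (N-iodosuccinimide, DMF) should give 3-hydroxy-6-(hydroxymethyl)-2-iodo-4H-pyran-4-one F4.
- Methylation as in step 2 gives 6-(hydroxymethyl)-2-iodo-3-methoxy-4H-pyran-4-one F5.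
- Benzylation as in step 3 gives 6-[(benzyloxy)methyl]-2-iodo-3-methoxy-4H-pyran-4-one F6.
- Bromination as in step 4 gives 2-[(benzyloxy)methyl]-3-bromo-6-iodo-5-methoxy-4H-pyran-4-one F7.
- The C–I bond of F7 undergoes oxidative addition well below the temperature needed for the C–Br bond, so coupling with 6 at room temperature should deliver 7.

**Further compounds**

F1 | step 8 | methyl 2-[1-(benzyloxy)-2-(tert-butyldimethylsilyloxy)prop-1-enyl]-5-methoxy-4-oxo-6-(2,3,4-trimethoxyphenyl)-4H-pyran-3-carboxylate (E/Z mixture) | COC(=O)c1c(C(OCc2ccccc2)=C(C)O[Si](C)(C)C(C)(C)C)oc(-c2ccc(OC)c(OC)c2OC)c(OC)c1=O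
F2 | step 8 | 8-(benzyloxy)-7-(tert-butyldimethylsilyloxy)-5-hydroxy-3-methoxy-2-(2,3,4-trimethoxyphenyl)-4H-chromen-4-one | COc1ccc(-c2oc3c(OCc4ccccc4)c(O[Si](C)(C)C(C)(C)C)cc(O)c3c(=O)c2OC)c(OC)c1OC
F3 | step 7 | 2-[1-(benzyloxy)-2-oxopropyl]-3-bromo-5-methoxy-6-(2,3,4-trimethoxyphenyl)-4H-pyran-4-one (racemic) | CC(=O)C(OCc1ccccc1)c1oc(-c2ccc(OC)c(OC)c2OC)c(OC)c(=O)c1Br
F4 | step 5 | 3-hydroxy-6-(hydroxymethyl)-2-iodo-4H-pyran-4-one | O=c1cc(CO)oc(I)c1O
F5 | step 5 | 6-(hydroxymethyl)-2-iodo-3-methoxy-4H-pyran-4-one | O=c1cc(CO)oc(I)c1OC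
F6 | step 5 | 6-[(benzyloxy)methyl]-2-iodo-3-methoxy-4H-pyran-4-one | O=c1cc(COCc2ccccc2)oc(I)c1OC
F7 | step 5 | 2-[(benzyloxy)methyl]-3-bromo-6-iodo-5-methoxy-4H-pyran-4-one | O=c1c(Br)c(COCc2ccccc2)oc(I)c1OC
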